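Constants read from two runs at other temperatures would have to be carried to 45 °C, so I leave them aside and divide the target formed by the reagent fed up to a given moment, a ratio that still depends on the moment of reading.

| flask | starting material | reagent | initiator | temperature | remark | time |
|---|---|---|---|---|---|---|
| north | 0.17 M | 0.091 M (fed, over 3.0 h) | 2.6 mM | 15 °C | run made earlier; the fed solution adds 0.20 times the starting volume |  |
| south | 0.31 M | 0.091 M (fed, over 3.0 h) | 2.6 mM | 37 °C | run made earlier; the fed solution adds 0.20 times the starting volume |  |
| larch | 0.13 M | 0.0910 M (fed, over 3.0 h) | 2.6 mM |  | at 5 °C until 3.0 h, from then on at 45 °C; the fed solution adds 0.20 times the starting volume | 6.0 h |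
| oak | 0.20 M | 0.0910 M (fed, over 3.0 h) | 2.6 mM |  | at 45 °C throughout; the fed solution adds 0.20 times the starting volume | 10 h |

north run (percent of the starting material charged)

| time / h | target / % | starting material / % |
|---|---|---|
| 0.500 | 3.0 | 98.0 |
| 1.00 | 7.9 | 90.6 |
| 1.50 | 16.0 | 84.1 |
| 2.00 | 21.6 | 78.1 |
| 2.50 | 28.9 | 70.8 |

south run (percent of the starting material charged)

| time / min | target / % | starting material / % |
|---|---|---|
| 4.00 | 0 | 99.7 |
| 8.00 | 0.4 | 98.6 |
| 15.0 | 1.6 | 98.7 |
| 25.0 | 1.5 | 96.7 |
| 50.0 | 7.0 | 92.9 |

(each reading ± 0.5 percentage points)

- every charge counts on the volume at the start, and the solution that is fed holds the whole dose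
- the numbers in the tables scatter with a standard deviation of 0.5 percentage points

1. the winner by amount of target, in percent of the starting material charged; "neither" if no more than 2 percentage points parts them (larch / oak / neither)
2. how much target is there at the end, in percent of the starting material charged: larch
3. how much target is there at the end, in percent of the starting material charged: oak

In larch and in oak the reagent is the smaller charge, so I treat it as the limiting reagent, and its dose is 70.0% of the starting material in larch and 45.5% in oak. In the north run, between 1.00 h and 2.50 h, the rise of target over the reagent fed in that interval is 0.785, so oak stands near 35.7%. The weak link is the temperature of that run, and the south run lies nearer to 45 °C. At 50.0 min the south run holds 0.0217 M of target against 0.0253 M of reagent fed, and this one reading, with its scatter of 0.5 points, gives 0.858 as the capture, the target formed over the reagent fed up to that moment. Assuming that this capture, read early in the feed of the south run, holds at the end of both flasks, I commit to 60.1% in larch and 39.1% in oak, so by this estimate larch leads by 21 points, well beyond the margin of 2 points.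

The forecast says larch, with 68.5% for larch and 45% for oak. Its oak figure differs from mine, being the whole dose turned into target, on the ground that “the reagent is consumed fully”.

The flasks give larch, with 67.1% in larch and 25.3% in oak.

    starting material + initiating radical → capped initiator + first chain carrier (k = 79000 M⁻¹ s⁻¹, Ea = 21.0 kJ mol⁻¹)
    reagent + first chain carrier ⇌ target + second chain carrier (K = 1.30, k = 2400 M⁻¹ s⁻¹, Ea = 39.0 kJ mol⁻¹, ΔH = −16.0 kJ mol⁻¹)
    initiator → 2 initiating radical (k = 6.30 × 10⁻⁶ s⁻¹, Ea = 88.0 kJ mol⁻¹)
    reagent ⇌ dormant form (K = 0.820, k = 2.70 × 10⁻⁵ s⁻¹, Ea = 99.0 kJ mol⁻¹, ΔH = 20.0 kJ mol⁻¹)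
    starting material + second chain carrier → released group + first chain carrier (k = 7600 M⁻¹ s⁻¹, Ea = 35.0 kJ mol⁻¹)
    2 first chain carrier → ended chains B (k = 3.10 × 10⁶ M⁻¹ s⁻¹, Ea = 20.0 kJ mol⁻¹)
    2 second chain carrier → ended chains A (k = 3.60 × 10⁸ M⁻¹ s⁻¹, Ea = 12.0 kJ mol⁻¹)
    (constants at 5 °C)

At the end, oak's capture is 0.555, less than the 0.858 I carried, while larch's is 0.959. In oak the half-life of reagent by the forward rate of the step into target alone is 0.11 h at 1.18 h but 75 d at 10.0 h, with initiator at 0.0293% of its charge at 3.00 h, and target moves from 23.4% at that time to 25.3% at the end, beside 13.0% of the reagent's own charge and 0.0239 M of dormant form. For oak's neighbour charged with 0.15 M of reagent, a dose of 75.0%, oak's capture gives 41.6%; that flask gives 39.4%.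

(The readings are simulated with made-up constants, noise included.)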